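A small charge of initiator, 0.82 mM, less than the 10 mM of substrate, starts a chain in each of these flasks. The first chain carrier meets coupling partner and gives target and the second chain carrier; that one meets substrate, gives back the first and sets released group free, which scavenger can take up. Substrate is the limiting reagent, with half the charge of coupling partner.

common to all: substrate 10 mM; initiator 0.82 mM

|  | coupling partner | transfer agent | scavenger | remark | time |
|---|---|---|---|---|---|
| south-east | 20 mM | 0.50 mM | 7.2 mM | run made earlier |  |
| east | 20 mM | 0.50 mM | 11 mM | run made earlier |  |
| alder | 20.0 mM | 0.500 mM | 10.0 mM |  | 3.0 h |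
| ash | 20.0 mM | 0.500 mM | 13.0 mM |  | 3.0 h |

| run | time / min | substrate / % | target / % |
|---|---|---|---|
| south-east | 12.0 | 94.3 | 4.4 |
| south-east | 30.0 | 86.8 | 8.6 |
| south-east | 60.0 | 80.1 | 15.5 |
| south-east | 90.0 | 70.6 | 23.8 |
| east | 12.0 | 94.3 | 3.5 |
| east | 30.0 | 87.1 | 10.8 |
| east | 60.0 | 79.5 | 17.4 |
| east | 90.0 | 70.3 | 24.2 |

(each reading ± 1 percentage point)

1. part of the substrate that has reacted at the end, alder
2. part of the substrate that has reacted at the end, ash
3. what raising the concentration of scavenger from its lowest to its highest value here does to the part of the substrate that has reacted (changes below 5 percentage points count as none) (no change / it rises / it falls)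

In both runs target climbs close to a straight line while substrate falls, so you can give the chain a pace and compare two times. One is the asked time, 180 min. The other is the run-through time: the time in which the chain, at the pace read from the last readings, would turn the whole substrate charge into target, here 375 min.

The last target readings of the two runs differ by 0.4 percentage points, less than the scatter of 1 point, with 7.2 mM and 11 mM of scavenger. So you leave scavenger out of the reckoning and expect no change, although ash, at 13.0 mM, lies above both runs.

Substrate missing from target at the last readings, taken as the mean of the two runs, is a gap of 5.55%. Your own reckoning carries it forward unchanged: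

asked time / run-through time = 48.0%

reacted = 48.0% + 5.55% = 53.6%

The forecast is a separate reckoning, an extrapolation of the substrate line to the asked time, and against your 53.6% it gives 54% for alder (46% to 64%), 54% for ash and no change, reasoning “so scavenger level does not affect the rate here”.

Alder reaches 50.2% and ash 50.1%, which is no change, a difference of −0.036 points. With the step from scavenger and released group struck out, alder still stands at 50.3%. The run-through time puts target at 48.0% by the asked time, and alder holds 46.4% of target at 3.00 h.

    2 first chain carrier → ended chains (k = 1.10 × 10⁷ L mol⁻¹ s⁻¹)
    transfer agent + first chain carrier → side product + idle radical (kL = 62700 L mol⁻¹ s⁻¹)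
    substrate + second chain carrier → released group + first chain carrier (k = 3.64 × 10⁵ L mol⁻¹ min⁻¹)
    scavenger + released group → scavenged by-product (k = 2.49 L mol⁻¹ min⁻¹)
    coupling partner + first chain carrier → target + second chain carrier (k = 1.25 × 10⁵ L mol⁻¹ s⁻¹)
    substrate + released group ⇌ idle adduct, settled at all times (K = 271 L mol⁻¹)
    2 idle radical → ended radicals (k = 3.30 × 10⁶ L mol⁻¹ s⁻¹)
    substrate + initiating radical → capped initiator + first chain carrier (k = 46700 L mol⁻¹ s⁻¹)
    initiator → 2 initiating radical (k = 2.14 × 10⁻⁴ min⁻¹)
    crystals ⇌ released group, rate k10*(cs10 - [released group]) while solid is left; crystals form when [released group] > cs10 (solubility = 0.200 mM, k = 0.551 min⁻¹)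

Now take ash with 2.5 mM of substrate, the other charges held. If the pace in mM holds, the run-through time shrinks with the charge to 93.8 min, shorter than the asked time, so this reckoning expects the whole charge to react within the asked time. The computed flask has 100% reacted, 0% substrate left and 98.7% as target.

The readings are simulated for substances that don't exist; the scatter is artificial.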